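Longipinane numbering: ring A is the enone ring (C1–C5, C11), ring B the cyclobutane (C4, C5, C11, C10), ring C the seven-membered ring (C5–C11). Everything rests on the C4–C10 bond of ring B. Quaternary C10 adjoins oxygenated C9, a masked trisubstituted epoxide, and C4 can be the β-carbon of a carvone-type C2 enone. These two electrophilic carbons are united reductively: Cp2TiCl opens the epoxide to the tertiary C10 radical, whose 4-exo attack on C4 closes ring B, sets C4 and C10 and frees the C9 hydroxyl. The precursor is a cis-fused bicyclo[5.4.0]undecane epoxy-enone, built from (1S,4R)-p-mentha-2,8-dien-1-ol by Ireland–Claisen rearrangement and ring-closing metathesis.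

Key step: step 9

Numbering remark: from compound 7 on, the longipinane numbers denote the atoms that end up at these positions in the target.
Assumption: (R)-BINAP is taken to direct the allyl transfer of step 4 to the aldehyde face that gives the (R)-carbinol. If the sense of induction is the opposite one, (S)-BINAP takes its place.

Step 1
Reactants: 1 (1S,4R)-p-mentha-2,8-dien-1-ol (hydroxyl and isopropenyl on the same ring face); 2 isobutyryl chloride
Product: 4 (1S,4R)-1-methyl-4-(prop-1-en-2-yl)cyclohex-2-en-1-yl 2-methylpropanoate, via lithium alkoxide 3 (not isolated)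
Conditions: n-BuLi, THF, −78 °C; then 2, −78 °C to rt
Reagents that add atoms: isobutyryl chloride (2), CC(C)C(=O)Cl
Why: O-acylation of the preformed lithium alkoxide (nucleophilic acyl substitution) esterifies the hindered tertiary allylic alcohol without the acid that would ionise it, and no stereocentre is touched.

Step 2
Reactants: 4 tertiary allylic isobutyrate
Product: 7 2-methyl-2-[(1S,6R)-3-methyl-6-(prop-1-en-2-yl)cyclohex-2-en-1-yl]propanoic acid, via silyl ketene acetal 5 (not isolated), via trimethylsilyl ester 6 (not isolated)
Conditions: LiN(i-Pr)2, THF, −78 °C; Me3SiCl, −78 °C to rt, then 60 °C; 1 M HCl work-up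
Reagents that add atoms: none
Why: Ireland–Claisen rearrangement: the [3,3] shift is suprafacial, so the new C5–C6 bond forms on the ring face that carried the C–O bond, which in 1 is the face of the isopropenyl group, and this sets C5 cis to C11, while the symmetric dimethylketene acetal terminus creates the gem-dimethyl carbon without a further stereocentre.

Step 3
Reactants: 7 carboxylic acid
Product: 8 2-methyl-2-[(1S,6R)-3-methyl-6-(prop-1-en-2-yl)cyclohex-2-en-1-yl]propan-1-ol
Conditions: LiAlH4, THF, 0 °C to reflux; aqueous work-up
Reagents that add atoms: none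
Why: Hydride reduction of the carboxylic acid to the neopentyl primary alcohol leaves the unactivated alkenes and both stereocentres untouched.

Step 4
Reactants: 8 neopentyl alcohol; 9 allyl acetate
Product: 11 (3R)-2-methyl-2-[(1S,6R)-3-methyl-6-(prop-1-en-2-yl)cyclohex-2-en-1-yl]hex-5-en-3-ol, via aldehyde 10 (not isolated)
Conditions: [Ir(cod)Cl]2 (2.5 mol %), (R)-BINAP (5 mol %), 4-chloro-3-nitrobenzoic acid (10 mol %), Cs2CO3 (20 mol %), 9, THF, 100 °C, sealed tube
Reagents that add atoms: allyl acetate (9), C=CCOC(C)=O
Why: Krische carbonyl allylation by transfer hydrogenation: the iridium catalyst dehydrogenates 8 to aldehyde 10 and adds the π-allyl fragment of 9 to one aldehyde face under control of the chiral ligand, which sets C7 as R because the resident stereocentres lie behind the quaternary carbon and are too remote to interfere.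

Step 5
Reactants: 11 homoallylic alcohol; 12 isovaleryl chloride
Product: 13 (3R)-2-methyl-2-[(1S,6R)-3-methyl-6-(prop-1-en-2-yl)cyclohex-2-en-1-yl]hex-5-en-3-yl 3-methylbutanoate
Conditions: 12, pyridine, DMAP (cat.), CH2Cl2, 0 °C to 40 °C
Reagents that add atoms: isovaleryl chloride (12), CC(C)CC(=O)Cl
Why: DMAP-catalysed acylation installs the final C7 isovalerate early, so that it also protects this hydroxyl through steps 6 to 13.

Step 6
Reactants: 13 triene ester
Product: 14 (3R)-2-methyl-2-[(1S,6R)-3-methyl-4-oxo-6-(prop-1-en-2-yl)cyclohex-2-en-1-yl]hex-5-en-3-yl 3-methylbutanoate (carvone-type enone with the ketone at C2)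
Conditions: Rh2(cap)4 (dirhodium tetracaprolactamate, 1 mol %), t-BuOOH (70 % in water), 1,2-dichloroethane, 40 °C
Reagents that add atoms: tert-butyl hydroperoxide, CC(C)(C)OO
Why: Radical allylic C–H oxidation (tert-butylperoxyl radical chain under dirhodium catalysis) attacks the only unhindered ring methylene next to the electron-rich trisubstituted alkene, since the other ring allylic position is a neopentyl methine and the isopropenyl and allyl groups offer less activated C–H bonds.

Step 7
Reactants: 14 enone diene
Product: 15 7-isovaleroyloxy-4,10-seco-longipina-3,9-dien-2-one (cis-fused bicyclo[5.4.0]undecadienone; H5 and H11 on one face and the C7 oxygen on the other)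
Conditions: second-generation Grubbs catalyst (5 mol %), toluene (2 mM), 80 °C
Reagents that add atoms: none
Why: Ring-closing metathesis joins the allyl and isopropenyl termini, which the cis arrangement on ring A and the gem-dimethyl group hold close, to the trisubstituted C9=C10 cycloheptene, while the electron-poor enone alkene does not engage the ruthenium carbene.

Step 8
Reactants: 15 bicyclic dienone
Product: 16 9,10-epoxy-7-isovaleroyloxy-4,10-seco-longipin-3-en-2-one (epoxide oxygen on the face of H5 and H11)
Conditions: mCPBA, CH2Cl2, 0 °C; aq. NaHCO3 wash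
Reagents that add atoms: 3-chloroperoxybenzoic acid, OOC(=O)c1cccc(Cl)c1
Why: Prilezhaev epoxidation picks the electron-rich C9=C10 alkene over the enone and should come from the convex face of the cis-fused bicycle, the face of H5 and H11 and remote from the C7 ester, which sets C9 (C10 is set anew in step 9).

Step 9
Reactants: 16 epoxy-enone
Product: 19 9-hydroxy-7-isovaleroyloxylongipinan-2-one (3-methyl syn to C10), via β-titanoxy radical 17 (not isolated), via titanium enolate 18 (not isolated)
Conditions: Cp2TiCl2 (2.5 equiv), Mn dust, THF, rt, slow addition of 16 at high dilution; then 1 M HCl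
Reagents that add atoms: none
Why: Cp2TiCl (trivalent titanium, made in the flask from Cp2TiCl2 and Mn) binds the epoxide oxygen and cleaves the C10–O bond homolytically, giving the more substituted tertiary radical 17 while the C9–O bond and the C9 configuration stay untouched. This nucleophilic radical adds to C4, the β-carbon of the enone, in a 4-exo-trig closure of ring B, and a second Cp2TiCl reduces the electrophilic α-keto radical at once to titanium enolate 18, which makes the otherwise reversible closure irreversible before acid frees the C9 alcohol and the C2 ketone. The closest known reaction type is the reductive epoxide opening–cyclisation with the Nugent–RajanBabu reagent, known in its 4-exo mode for 8,9-epoxycarvone derivatives, which give pinane-type hydroxy ketones. C4 and C10 are controlled by the cis ring fusion: the bulky C6 sits equatorial on ring A, so C10 is axial on C11 and reaches only the syn face of C4, and the doubly bridged cyclobutane admits no other relative configuration, whereas C3 arises from protonation of 18 on the less hindered C5 side and is erased in step 11. The step needs opening towards C10 and not C9 (secured by radical stability), attack at C4 and not at the equally distant carbonyl carbon C2 (secured by polarity matching and by the reversibility of addition to C=O), and closure faster than reduction or disproportionation of 17 (helped by high dilution and by the preorganised axial radical).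

Step 10
Reactants: 19 hydroxy ketone; 20 tigloyl chloride
Product: 21 7-isovaleroyloxy-9-tigloyloxylongipinan-2-one
Conditions: 20, pyridine, DMAP, CH2Cl2, 40 °C
Reagents that add atoms: tigloyl chloride (20), C/C=C(\C)C(=O)Cl
Why: DMAP-catalysed acylation of the neopentyl-type C9 alcohol proceeds with retention at C9, pyridine being too weak a base to deconjugate the tigloyl unit through its vinylketene, so that the E-alkene of 20 is carried over.

Step 11
Reactants: 21 diester ketone
Product: 22 7-isovaleroyloxy-9-tigloyloxylongipin-2-en-2-yl trifluoromethanesulfonate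
Conditions: Tf2O, 2,6-di-tert-butyl-4-methylpyridine, CH2Cl2, 0 °C to rt
Reagents that add atoms: trifluoromethanesulfonic anhydride, O=S(=O)(OS(=O)(=O)C(F)(F)F)C(F)(F)F
Why: Vinyl triflate formation through O-triflation and E1-like proton loss to the hindered pyridine favours the more substituted C2=C3 enol triflate and erases C3, and any C1=C2 isomer would, after step 12, feed the same allylic system in step 13.

Step 12
Reactants: 22 enol triflate
Product: 23 7-isovaleroyloxy-9-tigloyloxylongipin-2-ene
Conditions: Pd(OAc)2 (5 mol %), PPh3 (10 mol %), HCO2H, n-Bu3N, DMF, 60 °C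
Reagents that add atoms: none
Why: Palladium-catalysed formate reduction of the vinyl triflate (oxidative addition to zerovalent palladium, formate decarboxylation, reductive elimination) replaces the triflate by hydrogen without touching the esters or the conjugated tiglate alkene.

Step 13
Reactants: 23 trisubstituted alkene
Product: 24 (4R,5S,7R,9R,10R,11R)-7-isovaleroyloxy-9-tigloyloxylongipin-2-en-1-one (target)
Conditions: CrO3, 3,5-dimethylpyrazole, CH2Cl2, −20 °C
Reagents that add atoms: chromium trioxide, O=[Cr](=O)=O
Why: Allylic oxidation with the CrO3–3,5-dimethylpyrazole complex, the pinene-to-verbenone type of oxidation, converts the C1 methylene into the ketone, this being the only allylic CH2 of the C2=C3 alkene because C4 is a bridgehead, and the electron-poor tiglate is inert.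

Compound list
1 | (1S,4R)-p-mentha-2,8-dien-1-ol | CC(=C)[C@@H]1CC[C@](C)(O)C=C1 | starting material
2 | isobutyryl chloride | CC(C)C(=O)Cl | starting material
3 | lithium alkoxide of 1 | CC(=C)[C@@H]1CC[C@](C)(O[Li])C=C1 | intermediate
4 | (1S,4R)-1-methyl-4-(prop-1-en-2-yl)cyclohex-2-en-1-yl 2-methylpropanoate | CC(=C)[C@@H]1CC[C@](C)(OC(=O)C(C)C)C=C1 | intermediate
5 | trimethylsilyl ketene acetal of 4 | CC(=C)[C@@H]1CC[C@](C)(OC(O[Si](C)(C)C)=C(C)C)C=C1 | intermediate
6 | trimethylsilyl ester of 7 | CC(=C)[C@@H]1CCC(C)=C[C@@H]1C(C)(C)C(=O)O[Si](C)(C)C | intermediate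
7 | 2-methyl-2-[(1S,6R)-3-methyl-6-(prop-1-en-2-yl)cyclohex-2-en-1-yl]propanoic acid | CC(=C)[C@@H]1CCC(C)=C[C@@H]1C(C)(C)C(=O)O | intermediate
8 | 2-methyl-2-[(1S,6R)-3-methyl-6-(prop-1-en-2-yl)cyclohex-2-en-1-yl]propan-1-ol | CC(=C)[C@@H]1CCC(C)=C[C@@H]1C(C)(C)CO | intermediate
9 | allyl acetate | C=CCOC(C)=O | starting material
10 | 2-methyl-2-[(1S,6R)-3-methyl-6-(prop-1-en-2-yl)cyclohex-2-en-1-yl]propanal | CC(=C)[C@@H]1CCC(C)=C[C@@H]1C(C)(C)C=O | intermediate
11 | (3R)-2-methyl-2-[(1S,6R)-3-methyl-6-(prop-1-en-2-yl)cyclohex-2-en-1-yl]hex-5-en-3-ol | CC(=C)[C@@H]1CCC(C)=C[C@@H]1C(C)(C)[C@H](O)CC=C | intermediate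
12 | isovaleryl chloride (3-methylbutanoyl chloride) | CC(C)CC(=O)Cl | starting material
13 | isovalerate of 11 | CC(=C)[C@@H]1CCC(C)=C[C@@H]1C(C)(C)[C@H](OC(=O)CC(C)C)CC=C | intermediate
14 | carvone-type enone (4-oxo derivative of 13) | CC(=C)[C@@H]1CC(=O)C(C)=C[C@@H]1C(C)(C)[C@H](OC(=O)CC(C)C)CC=C | intermediate
15 | 7-isovaleroyloxy-4,10-seco-longipina-3,9-dien-2-one | CC1=CC[C@@H](OC(=O)CC(C)C)C(C)(C)[C@H]2C=C(C)C(=O)C[C@H]21 | intermediate
16 | 9,10-epoxy-7-isovaleroyloxy-4,10-seco-longipin-3-en-2-one | C[C@@]12O[C@@H]1C[C@@H](OC(=O)CC(C)C)C(C)(C)[C@H]3C=C(C)C(=O)C[C@H]32 | intermediate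
17 | C10 tertiary radical with C9–O–TiCp2Cl | C[C]1[C@H](O[Ti](Cl)(C2C=CC=C2)C2C=CC=C2)C[C@@H](OC(=O)CC(C)C)C(C)(C)[C@H]2C=C(C)C(=O)C[C@H]21 | intermediate
18 | tricyclic C2 titanium enolate, C9 titanium alkoxide | Cl[Ti](C4C=CC=C4)(C4C=CC=C4)O[C@@H]1C[C@@H](OC(=O)CC(C)C)C(C)(C)[C@@H]2[C@H]3CC(O[Ti](Cl)(C4C=CC=C4)C4C=CC=C4)=C(C)[C@@H]2[C@]31C | intermediate
19 | 9-hydroxy-7-isovaleroyloxylongipinan-2-one | O[C@@H]1C[C@@H](OC(=O)CC(C)C)C(C)(C)[C@@H]2[C@H]3CC(=O)[C@H](C)[C@@H]2[C@]31C | intermediate
20 | tigloyl chloride ((E)-2-methylbut-2-enoyl chloride) | C/C=C(\C)C(=O)Cl | starting material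
21 | 7-isovaleroyloxy-9-tigloyloxylongipinan-2-one | C/C=C(\C)C(=O)O[C@@H]1C[C@@H](OC(=O)CC(C)C)C(C)(C)[C@@H]2[C@H]3CC(=O)[C@H](C)[C@@H]2[C@]31C | intermediate
22 | 7-isovaleroyloxy-9-tigloyloxylongipin-2-en-2-yl triflate | C/C=C(\C)C(=O)O[C@@H]1C[C@@H](OC(=O)CC(C)C)C(C)(C)[C@@H]2[C@H]3CC(OS(=O)(=O)C(F)(F)F)=C(C)[C@@H]2[C@]31C | intermediate
23 | 7-isovaleroyloxy-9-tigloyloxylongipin-2-ene | C/C=C(\C)C(=O)O[C@@H]1C[C@@H](OC(=O)CC(C)C)C(C)(C)[C@@H]2[C@H]3CC=C(C)[C@@H]2[C@]31C | intermediate
24 | (4R,5S,7R,9R,10R,11R)-7-isovaleroyloxy-9-tigloyloxylongipin-2-en-1-one | C/C=C(\C)C(=O)O[C@@H]1C[C@@H](OC(=O)CC(C)C)C(C)(C)[C@@H]2[C@H]3C(=O)C=C(C)[C@@H]2[C@]31C | target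

Total step count: 13. Longest linear sequence: 13 steps (1 to 24).

Steps most likely to fail

Step 9. The tertiary radical may be reduced by a second titanium centre, or may disproportionate, faster than the strained four-membered ring closes. The fallback sets out from 16 and comes back at 19. The epoxide is isomerised on purpose with diethylaluminium 2,2,6,6-tetramethylpiperidide (toluene, 0 °C) to the exocyclic-methylene allylic alcohol F1. Hydrogen-atom transfer from an iron hydride (Fe(acac)3, PhSiH3, EtOH, 60 °C) to the CH2 terminus then regenerates the same C10 radical, now with no stoichiometric one-electron reductant for alkyl radicals present. The reductive olefin–enone coupling (Giese-type 4-exo closure) gives 19.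

Step 6. Hydrogen abstraction may be unselective among the allylic sites, or oxygen may be delivered with allylic shift to C4. The fallback sets out from 13 and comes back at 14. It replaces the radical chain by a pericyclic sequence. SeO2 (cat.) with t-BuOOH in CH2Cl2 at 0 °C attacks the most nucleophilic, trisubstituted alkene by ene reaction and [2,3]-sigmatropic shift at the ring methylene of its more substituted end, giving the carveol-type allylic alcohol F2. Dess–Martin periodinane then oxidises F2 to 14.

Step 8. Facial selectivity of the peracid on the flexible cycloheptene may be poor or may favour the concave face. The fallback sets out from 15 and comes back at 16 and inverts the facial outcome. N-bromosuccinimide in aqueous acetone forms the bromonium ion on the face the peracid prefers. Water opens it at tertiary C10 from the opposite face to give the bromohydrin F3. K2CO3 in acetone then closes the epoxide on the face of the new hydroxyl.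

Further compounds
F1 | step 9 | 9-hydroxy-7-isovaleroyloxy-10-methylidene-4,10-seco-longipin-3-en-2-one (exocyclic-methylene allylic alcohol) | C=C1[C@H](O)C[C@@H](OC(=O)CC(C)C)C(C)(C)[C@H]2C=C(C)C(=O)C[C@H]21
F2 | step 6 | carveol-type allylic alcohol (4-hydroxy derivative of 13, hydroxyl trans to the isopropenyl group) | CC(=C)[C@@H]1C[C@@H](O)C(C)=C[C@@H]1C(C)(C)[C@H](OC(=O)CC(C)C)CC=C
F3 | step 8 | 9-bromo-10-hydroxy-7-isovaleroyloxy-4,10-seco-longipin-3-en-2-one (hydroxyl on the face of H5 and H11, bromine on the other face) | C[C@@]1(O)[C@@H](Br)C[C@@H](OC(=O)CC(C)C)C(C)(C)[C@H]2C=C(C)C(=O)C[C@H]21
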